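The earlier runs and the new flask are calculated for substances that don't exist.

| setting | birch | alder | flask |
|---|---|---|---|
| substrate | 0.026 M | 0.026 M | 0.026 M |
| reagent | 0.70 equiv | 0.35 equiv | 0.700 equiv |
| initiator | 2 mol% | 2 mol% | 2 mol% |
| temperature | 80 °C | 80 °C | 80 °C |
| remark | the very flask that is asked about, followed so far | run made earlier |  |
| time |  |  | 4.0 min |

birch run (percent of the substrate charged)

| time / min | product / % | substrate / % |
|---|---|---|
| 0.833 | 43.8 | 55.1 |
| 1.50 | 44.7 | 54.3 |
| 2.50 | 43.5 | 53.8 |
| 3.00 | 43.1 | 53.2 |

alder run (percent of the substrate charged)

| time / s | product / % | substrate / % |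
|---|---|---|
| 10.0 | 29.3 | 70.0 |
| 30.0 | 28.3 | 69.7 |
| 50.0 | 29.2 | 69.9 |
| 80.0 | 29.1 | 69.2 |

(scatter of a reading: 0.5 percentage points)

- amber: change nothing and wait 2.0 min more
- red: at 4.0 min add reagent, 100% of the amount charged, then wait 2.0 min
- violet: at 4.0 min take out 90% of the product then present, then wait 2.0 min
- teal: at 4.0 min raise the temperature by 10 K, then wait 2.0 min

- product taken out counts as made
- the analysis behind the earlier runs scatters by 0.5 percentage points, standard deviation
- the earlier runs do not show what temperature does; that part of a forecast is a guess
- additions bring no volume worth counting

- product, in percent of the substrate first charged, at 4.0 min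
- which option adds most product ("none" when 2 percentage points or less is all one gets) (amber / red / violet / teal / none)
- product present, with what was taken out counted in, in percent of the substrate first charged, after red
- product present, with what was taken out counted in, in percent of the substrate first charged, after teal

Of the substrate charged, the birch flask, which is the flask asked about, holds about 43.8% as product, and the alder flask about 29.0%. Take time first. By hand, a running reaction adds product between readings, but product in birch shows no rise from 0.833 min to 3.00 min against a scatter of 0.5 percentage points, and product in alder shows none from 10.0 s to 80.0 s. So we put now at 43.8% and expect no gain from amber.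

Reagent comes next. We count each product as one turnover costing one reagent, and alder then returned 0.828 of its charge. Going from alder to birch, the slope reads 0.423: this is the return on reagent, the product gained per reagent added, both as fractions of the substrate charge. It already stands lower than alder's figure. Applied to red, it gives 73.4%, and we read that as the high side.

Taking out product regrows it if the level is a balance, but not if it marks the end of a dose. We bet on the end of a dose, so violet gains nothing. The runs show no temperature, so for teal we guess 43.8% again.

The forecast gives 43.4% now, red as best, 61% after red and 43% after teal, holding that “this looks like a fast balance”. Of the figures asked for, the one after red is where we part, ours being higher than its figure.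

The flask gives 44.0% at 4.0 min. Red adds 25 points to reach 69.4%, teal ends at 44.0%, and amber, violet and teal add 0 points, 0 points and 0 points, so the best is red.

    initiator → 2 initiating radical (k = 0.00770 s⁻¹, Ea = 85.0 kJ mol⁻¹)
    substrate + initiating radical → chain carrier (k = 1.10 × 10⁶ M⁻¹ s⁻¹, Ea = 31.0 kJ mol⁻¹)
    reagent + chain carrier → product + initiating radical (k = 1.80 × 10⁷ M⁻¹ s⁻¹, Ea = 18.0 kJ mol⁻¹)
    2 initiating radical → ended chains A (k = 2.10 × 10⁸ M⁻¹ s⁻¹, Ea = 16.0 kJ mol⁻¹)
    2 chain carrier → ended chains B (k = 5.00 × 10⁸ M⁻¹ s⁻¹, Ea = 10.0 kJ mol⁻¹)
    2 reagent → homo dimer (k = 13.0 M⁻¹ s⁻¹, Ea = 55.0 kJ mol⁻¹)
    (constants at 80 °C)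

In this flask reagent, the limiting reagent, is under a fiftieth of its charge by 0.0746 min. Red's dose returned 0.364, lower than our slope, which leaves us 4.0 points high and the forecast 8.4 points low. A neighbour flask with 0.170 equiv of reagent holds 16.1% product at 4.0 min, so from there to alder the return reads 0.717, higher than our slope. Left until 40.0 min, this flask keeps 44.0% product, while substrate moves from 52.8% to 52.1% and ended chains B from 3.27% to 3.90% of the substrate charged, and initiator from 15.8% to 0% of its own charge.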